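(The runs are simulated for an exercise, and the scatter is random.)

- The pitfall in this flask is to chase four curves one by one, so I follow two things: the pool, meaning starting material, target and isomer of the product taken together, and how fast it shrinks.

| flask | starting material | catalyst | remark | time |
|---|---|---|---|---|
| east | 0.050 M | 20 mol% | run made earlier |  |
| north | 0.050 M | 31 mol% | run made earlier |  |
| south | 0.10 M | 14 mol% | run made earlier |  |
| autumn | 0.050 M | 14 mol% |  | 3.0 min |
| summer | 0.050 M | 14 mol% |  | 5.0 min |

| run | time / s | target / % | starting material / % | over-reaction product / % | isomer of the product / % |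
|---|---|---|---|---|---|
| east | 10.0 | 18 | 70 | 2 | 10 |
| east | 15.0 | 19 | 59 | 3 | 18 |
| east | 30.0 | 21 | 41 | 7 | 32 |
| east | 50.0 | 19 | 27 | 13 | 41 |
| east | 60.0 | 18 | 25 | 15 | 45 |
| east | 80.0 | 18 | 22 | 17 | 48 |
| east | 120 | 14 | 18 | 26 | 45 |
| north | 10.0 | 23 | 62 | 2 | 17 |
| north | 15.0 | 21 | 50 | 3 | 21 |
| north | 30.0 | 17 | 31 | 5 | 41 |
| north | 50.0 | 19 | 22 | 12 | 48 |
| north | 60.0 | 15 | 22 | 15 | 46 |
| north | 80.0 | 16 | 17 | 17 | 50 |
| north | 120 | 14 | 15 | 26 | 46 |
| south | 10.0 | 20 | 63 | 3 | 15 |
| south | 15.0 | 22 | 54 | 2 | 23 |
| south | 30.0 | 23 | 33 | 6 | 40 |
| south | 60.0 | 17 | 22 | 15 | 48 |
| south | 120 | 13 | 17 | 29 | 44 |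

(readings scatter by 1.5 percentage points)



- which of these there is most of at the end, counted by the starting material in it, autumn (isomer of the product / starting material / over-reaction product / target)
- which of these there is most of at the end, counted by the starting material in it, summer (isomer of the product / starting material / over-reaction product / target)
- amount of the one of these that there is most of at the end, in percent of the starting material charged, autumn
- amount of the one of these that there is most of at the end, in percent of the starting material charged, summer

- First instants: in the east run, at 0.0100 M of catalyst, starting material falls to 70% by 10.0 s, which reads as a first-order constant of 0.0357 s⁻¹. Taking that as proportional to catalyst, autumn's 0.00700 M gives 0.0250 s⁻¹, a half-time of 27.8 s, shorter than the 3.0 min asked.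
- Middle: by 30.0 s the east run holds more isomer of the product than target, 32% against 21%. Catalyst times time in autumn at 3.0 min is 1.05 of the east value at 120 s, so I borrow the east shares there, with isomer of the product at 0.608 of the pool.
- End: east and north both read 26% of over-reaction product at 120 s, despite loadings of 20 mol% and 31 mol%. I therefore replace the shrinking by its mean over the last stretch: the leak constant, the natural logarithm of the ratio of two pools divided by the time between them, a pseudo-first-order constant.
- East has the lowest catalyst concentration of the runs, and its pool, counted as what is not over-reaction product, goes from 85.0% to 74.0% between 60.0 s and 120 s, so the leak reads 0.00231 s⁻¹.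
- My reckoning for autumn, carrying the east pool on from 120 s: the pool is 64.4%, so over-reaction product is 35.6% and isomer of the product 39.2%. That lead of 3.6 percentage points is thin against a scatter of 1.5 points, but I commit to the isomer.
- My reckoning for summer, carrying the same east pool on: the pool is 48.8%, so over-reaction product leads at 51.2%, with isomer of the product at 29.7%.
- The forecast differs from me: it has the pool decaying at about 0.0027 per second and names over-reaction product at 38% for autumn and over-reaction product at 54% for summer, with the words “Slower isomerisation at low catalyst slightly favours the over-reaction product”.

    target → over-reaction product (k = 0.0130 s⁻¹)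
    isomer of the product ⇌ starting material (k = 0.00230 s⁻¹)
    target + catalyst ⇌ isomer of the product + catalyst, rate k3*[catalyst]*[target] forward; the back reaction follows from the equilibrium constant (K = 3.00, k = 5.80 L mol⁻¹ s⁻¹)
    starting material + catalyst ⇌ target + catalyst, rate k4*[starting material]*[catalyst] forward; the back reaction follows from the equilibrium constant (K = 0.970, k = 3.40 L mol⁻¹ s⁻¹)

- The flask gives isomer of the product at 40.3% in autumn, with over-reaction product at 34.5%, and over-reaction product at 50.2% in summer. Autumn's leader is where the forecast and I part. Autumn and summer are one recipe read at two times, so the leak carried from autumn's pool gives 50.4% of over-reaction product at 5.0 min. The neighbour is summer's flask read at 8.0 min: the leak carried from summer's pool gives 67.1% of over-reaction product, and that flask holds 66.9%.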